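**Retrosynthetic overview**
1. Target ⇐ ring-A C3=C4 alkene (epoxidation, then trans-diaxial hydrolysis) and norbornene C13=C14 (exo-face diimide reduction).
2. Ring B and the norbornene ⇐ one intramolecular Diels–Alder reaction of a 1-alkyl-2-isopropylcyclopentadiene (tethered to C10 through C9–C8) with the (E)-methoxyvinyl group on C5; this sets C6, C7, C11 and C12.
3. Cyclopentadiene ⇐ B-alkyl Suzuki coupling of the C10 vinyl group with 2-iodocyclopentenone, isopropyl addition, dehydration. Enol ether ⇐ C5–CH2OH, made by a Still–Wittig shift from the C3 allylic alcohol.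
4. Ring A ⇐ catalytic enantioselective Diels–Alder reaction of a 2-siloxydiene with (E)-3-bromo-2-methylacrolein (C1–Br and C10 set together, no endo/exo question).
5. Ring order: A (step 3), then the bought cyclopentene ring, then ring B and the second norbornane ring together (step 15).

Assumption: locants are C1 (CHBr), C2, C3 (CHOH), C4 (C(OH)Me), C5, C10 (CMe) for ring A; C5–C10 for ring B; C6, C7, C11 (CHOMe), C12 (bridgehead CH), C13, C14 (CH-iPr), C15 (CH2 bridge) for the norbornane; β is the face of the C10 methyl.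

**Step 1**
Reactants: 1 3-methylbut-3-en-2-one
Product: 2 triisopropyl[(3-methylbuta-1,3-dien-2-yl)oxy]silane
Conditions: TIPSOTf, Et3N, CH2Cl2, 0 °C
Reagents that add atoms: triisopropylsilyl trifluoromethanesulfonate, CC(C)[Si](C(C)C)(C(C)C)OS(=O)(=O)C(F)(F)F
Why: Soft enolisation and O-silylation at the only enolisable position (silyl enol ether formation) gives the 2-siloxydiene.

**Step 2**
Reactants: 3 2-methylprop-2-enal (methacrolein)
Product: 5 (E)-3-bromo-2-methylprop-2-enal, via 2,3-dibromo-2-methylpropanal 4 (not isolated)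
Conditions: Br2, CH2Cl2, −78 to 0 °C; then Et3N, 0 °C to rt
Reagents that add atoms: bromine, BrBr
Why: Bromine addition followed by dehydrobromination gives the more stable E isomer, with Br trans to CHO and cis to the methyl.

**Step 3**
Reactants: 2 triisopropyl[(3-methylbuta-1,3-dien-2-yl)oxy]silane; 5 (E)-3-bromo-2-methylprop-2-enal
Product: 6 (1R,6S)-6-bromo-1,3-dimethyl-4-[(triisopropylsilyl)oxy]cyclohex-3-ene-1-carbaldehyde
Conditions: (R)-3,3-diphenyl-1-(o-tolyl)tetrahydro-1H,3H-pyrrolo[1,2-c][1,3,2]oxazaborole (20 mol%), Tf2NH (16 mol%), CH2Cl2, −78 to −40 °C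
Reagents that add atoms: none
Why: Oxazaborolidinium-catalysed enantioselective Diels–Alder reaction in which the siloxy group directs the formyl carbon para to it, the E dienophile puts Br cis to the C10 methyl, and the catalyst (the antipode of the one that gives the (2R)-exo adduct from 2-bromoacrolein and cyclopentadiene, to be confirmed on that benchmark) exposes the Cα-Re face to set C10 and C1; both diene termini are CH2, so there is no endo/exo issue.

**Step 4**
Reactants: 6 (1R,6S)-6-bromo-1,3-dimethyl-4-[(triisopropylsilyl)oxy]cyclohex-3-ene-1-carbaldehyde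
Product: 7 {[(4R,5S)-5-bromo-4-ethenyl-2,4-dimethylcyclohex-1-en-1-yl]oxy}triisopropylsilane
Conditions: Ph3PCH3Br, KOtBu, THF, 0 °C
Reagents that add atoms: methyltriphenylphosphonium bromide, C[P+](c1ccccc1)(c1ccccc1)c1ccccc1.[Br-]
Why: Wittig methylenation of an aldehyde that has no α-hydrogen, so neither epimerisation nor loss of HBr by E1cB is possible.

**Step 5**
Reactants: 7 {[(4R,5S)-5-bromo-4-ethenyl-2,4-dimethylcyclohex-1-en-1-yl]oxy}triisopropylsilane
Product: 8 (4S,5S)-5-bromo-4-ethenyl-2,4-dimethylcyclohex-2-en-1-one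
Conditions: Pd(OAc)2 (1.1 equiv), MeCN, 23 °C; crude product used at once
Reagents that add atoms: none
Why: Saegusa–Ito oxidation converts the silyl enol ether regiospecifically into the C4=C5 enone under base-free conditions, which keeps the β-bromo ketone from eliminating HBr.

**Step 6**
Reactants: 8 (4S,5S)-5-bromo-4-ethenyl-2,4-dimethylcyclohex-2-en-1-one
Product: 9 (1R,4S,5S)-5-bromo-4-ethenyl-2,4-dimethylcyclohex-2-en-1-ol
Conditions: (S)-1-methyl-3,3-diphenyltetrahydro-1H,3H-pyrrolo[1,2-c][1,3,2]oxazaborole (20 mol%), catecholborane, toluene, −78 °C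
Reagents that add atoms: none
Why: Corey–Bakshi–Shibata reduction under reagent control, with the C=C arm of the enone as the large group, gives the 3β-alcohol (cis to Br and to the C10 methyl).

**Step 7**
Reactants: 9 (1R,4S,5S)-5-bromo-4-ethenyl-2,4-dimethylcyclohex-2-en-1-ol
Product: 10 tributyl({[(1R,4S,5S)-5-bromo-4-ethenyl-2,4-dimethylcyclohex-2-en-1-yl]oxy}methyl)stannane
Conditions: KH, Bu3SnCH2I, THF, 0 °C to rt
Reagents that add atoms: tributyl(iodomethyl)stannane, CCCC[Sn](CCCC)(CCCC)CI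
Why: Williamson etherification of the potassium alkoxide with the reactive primary iodide leaves the hindered secondary bromide untouched.

**Step 8**
Reactants: 10 tributyl({[(1R,4S,5S)-5-bromo-4-ethenyl-2,4-dimethylcyclohex-2-en-1-yl]oxy}methyl)stannane
Product: 11 [(1R,5S,6S)-5-bromo-6-ethenyl-2,6-dimethylcyclohex-2-en-1-yl]methanol
Conditions: n-BuLi, THF, −78 °C
Reagents that add atoms: none
Why: Still–Wittig [2,3]-sigmatropic rearrangement, in which fast tin–lithium exchange is followed by a suprafacial shift that delivers CH2O to the β face of C5 (the face of the C3–O bond) and moves the alkene to C3=C4, so C5 is set cis to the C10 methyl and to Br.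

**Step 9**
Reactants: 11 [(1R,5S,6S)-5-bromo-6-ethenyl-2,6-dimethylcyclohex-2-en-1-yl]methanol
Product: 12 (1R,5S,6S)-5-bromo-6-ethenyl-2,6-dimethylcyclohex-2-ene-1-carbaldehyde
Conditions: Dess–Martin periodinane, CH2Cl2, 0 °C
Reagents that add atoms: none
Why: Dess–Martin oxidation under near-neutral conditions avoids epimerisation or conjugation of the β,γ-unsaturated aldehyde.

**Step 10**
Reactants: 12 (1R,5S,6S)-5-bromo-6-ethenyl-2,6-dimethylcyclohex-2-ene-1-carbaldehyde
Product: 13 (3R,4S,5S)-5-bromo-4-ethenyl-3-[(E)-2-iodoethenyl]-2,4-dimethylcyclohex-1-ene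
Conditions: CrCl2, CHI3, THF/dioxane, 0 °C to rt
Reagents that add atoms: iodoform, IC(I)I
Why: Takai olefination gives the (E)-vinyl iodide selectively under non-basic conditions that do not touch the unactivated alkyl bromide.

**Step 11**
Reactants: 13 (3R,4S,5S)-5-bromo-4-ethenyl-3-[(E)-2-iodoethenyl]-2,4-dimethylcyclohex-1-ene
Product: 14 (3R,4S,5S)-5-bromo-4-ethenyl-3-[(E)-2-methoxyethenyl]-2,4-dimethylcyclohex-1-ene
Conditions: CuI (10 mol%), 3,4,7,8-tetramethyl-1,10-phenanthroline (20 mol%), Cs2CO3, MeOH, toluene, 80 °C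
Reagents that add atoms: methanol, CO
Why: Copper-catalysed Ullmann-type C–O coupling of a vinyl iodide with an alcohol proceeds with retention of alkene geometry and gives the (E)-enol ether.

**Step 12**
Reactants: 15 cyclopent-2-en-1-one
Product: 16 2-iodocyclopent-2-en-1-one
Conditions: I2, pyridine, CH2Cl2, 0 °C to rt
Reagents that add atoms: iodine, II
Why: α-Iodination of the enone by pyridine conjugate addition, enolate iodination and elimination (Johnson procedure).

**Step 13**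
Reactants: 14 (3R,4S,5S)-5-bromo-4-ethenyl-3-[(E)-2-methoxyethenyl]-2,4-dimethylcyclohex-1-ene; 16 2-iodocyclopent-2-en-1-one
Product: 18 2-{2-[(1S,2R,6S)-6-bromo-2-[(E)-2-methoxyethenyl]-1,3-dimethylcyclohex-3-en-1-yl]ethyl}cyclopent-2-en-1-one, via B-alkyl-9-BBN borane 17 (not isolated)
Conditions: 9-BBN, THF, 0 °C to rt; then 16, Pd(dppf)Cl2 (5 mol%), Ph3As, Cs2CO3, DMF/H2O, rt
Reagents that add atoms: none
Why: 9-BBN hydroborates the monosubstituted vinyl group far faster than the trisubstituted ring alkene or the hindered 1,2-disubstituted enol ether, and the B-alkyl Suzuki–Miyaura coupling with the α-iodoenone joins C8 to the cyclopentenone.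

**Step 14**
Reactants: 18 2-{2-[(1S,2R,6S)-6-bromo-2-[(E)-2-methoxyethenyl]-1,3-dimethylcyclohex-3-en-1-yl]ethyl}cyclopent-2-en-1-one
Product: 19 2-{2-[(1S,2R,6S)-6-bromo-2-[(E)-2-methoxyethenyl]-1,3-dimethylcyclohex-3-en-1-yl]ethyl}-1-(propan-2-yl)cyclopent-2-en-1-ol (both carbinol epimers)
Conditions: iPrMgCl, CeCl3, THF, −78 °C
Reagents that add atoms: isopropylmagnesium chloride, CC(C)[Mg]Cl
Why: Organocerium 1,2-addition to the enone avoids enolisation and conjugate addition, and the new carbinol centre is lost in the next step.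

**Step 15**
Reactants: 19 2-{2-[(1S,2R,6S)-6-bromo-2-[(E)-2-methoxyethenyl]-1,3-dimethylcyclohex-3-en-1-yl]ethyl}-1-(propan-2-yl)cyclopent-2-en-1-ol
Product: 21 tetracyclic diene (target skeleton with C3=C4 and C13=C14 double bonds; 1β-Br; 5α-H; 6β-H; 11-endo-OMe; C15 bridge on the α face of C7), via cyclopentadiene 20 (not isolated)
Conditions: Burgess reagent, toluene, 50 °C; then iPr2NEt (cat.), BHT, toluene (0.005 M), 180 °C, sealed tube
Reagents that add atoms: none
Why: Dehydration and 1,5-hydrogen shifts give the 1-alkyl-2-isopropylcyclopentadiene, whose intramolecular Diels–Alder reaction with the (E)-enol ether closes ring B and the norbornene in one operation; only the tautomer with the tether on a diene terminus can cyclise, the tether bridges exo through a chair-like ring B trans-fused to ring A (H6 axial, C15 bridge axial on C7), and the E geometry then places OMe endo, which sets C6, C7, C11 and C12, while the hindered trisubstituted ring-A alkene does not compete.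

**Step 16**
Reactants: 21 tetracyclic diene
Product: 22 tetracyclic mono-alkene (as 21 with C13–C14 saturated; 14-endo-isopropyl; C3=C4 retained)
Conditions: 2-nitrobenzenesulfonylhydrazide, Et3N, CH2Cl2, rt
Reagents that add atoms: none
Why: Diimide reduction adds two hydrogens syn to the exo face of the strained norbornene only, which puts the isopropyl group endo at C14 and leaves the unstrained ring-A alkene and the C–Br bond intact.

**Step 17**
Reactants: 22 tetracyclic mono-alkene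
Product: 24 CNP0130529.1 (target; 1β-Br, 3α-OH, 4β-OH, 4α-Me), via 3α,4α-epoxide 23 (not isolated)
Conditions: mCPBA, CH2Cl2, 0 °C; then HClO4 (cat.), THF/H2O, rt
Reagents that add atoms: 3-chloroperoxybenzoic acid, OOC(=O)c1cccc(Cl)c1; water, O
Why: Prilezhaev epoxidation from the α face (anti to the axial C10 methyl) followed by acid-catalysed trans-diaxial (Fürst–Plattner) opening by water at the tertiary C4 with inversion gives the 3α,4β-diol, and the β-epoxide would give the same diaxial diol.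

**Compound list**
1 | 3-methylbut-3-en-2-one | CC(=O)C(C)=C | starting material
2 | triisopropyl[(3-methylbuta-1,3-dien-2-yl)oxy]silane | C=C(C)C(=C)O[Si](C(C)C)(C(C)C)C(C)C | intermediate
3 | 2-methylprop-2-enal | CC(=C)C=O | starting material
4 | 2,3-dibromo-2-methylpropanal (racemic) | O=CC(C)(Br)CBr | intermediate
5 | (E)-3-bromo-2-methylprop-2-enal | O=C/C(C)=C/Br | intermediate
6 | (1R,6S)-6-bromo-1,3-dimethyl-4-[(triisopropylsilyl)oxy]cyclohex-3-ene-1-carbaldehyde | O=C[C@@]1(C)CC(C)=C(O[Si](C(C)C)(C(C)C)C(C)C)C[C@@H]1Br | intermediate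
7 | {[(4R,5S)-5-bromo-4-ethenyl-2,4-dimethylcyclohex-1-en-1-yl]oxy}triisopropylsilane | C=C[C@@]1(C)CC(C)=C(O[Si](C(C)C)(C(C)C)C(C)C)C[C@@H]1Br | intermediate
8 | (4S,5S)-5-bromo-4-ethenyl-2,4-dimethylcyclohex-2-en-1-one | C=C[C@@]1(C)C=C(C)C(=O)C[C@@H]1Br | intermediate
9 | (1R,4S,5S)-5-bromo-4-ethenyl-2,4-dimethylcyclohex-2-en-1-ol | C=C[C@@]1(C)C=C(C)[C@H](O)C[C@@H]1Br | intermediate
10 | tributyl({[(1R,4S,5S)-5-bromo-4-ethenyl-2,4-dimethylcyclohex-2-en-1-yl]oxy}methyl)stannane | C=C[C@@]1(C)C=C(C)[C@H](OC[Sn](CCCC)(CCCC)CCCC)C[C@@H]1Br | intermediate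
11 | [(1R,5S,6S)-5-bromo-6-ethenyl-2,6-dimethylcyclohex-2-en-1-yl]methanol | C=C[C@@]1(C)[C@H](CO)C(C)=CC[C@@H]1Br | intermediate
12 | (1R,5S,6S)-5-bromo-6-ethenyl-2,6-dimethylcyclohex-2-ene-1-carbaldehyde | C=C[C@@]1(C)[C@H](C=O)C(C)=CC[C@@H]1Br | intermediate
13 | (3R,4S,5S)-5-bromo-4-ethenyl-3-[(E)-2-iodoethenyl]-2,4-dimethylcyclohex-1-ene | C=C[C@@]1(C)[C@H](/C=C/I)C(C)=CC[C@@H]1Br | intermediate
14 | (3R,4S,5S)-5-bromo-4-ethenyl-3-[(E)-2-methoxyethenyl]-2,4-dimethylcyclohex-1-ene | C=C[C@@]1(C)[C@H](/C=C/OC)C(C)=CC[C@@H]1Br | intermediate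
15 | cyclopent-2-en-1-one | O=C1CCC=C1 | starting material
16 | 2-iodocyclopent-2-en-1-one | O=C1CCC=C1I | intermediate
17 | 9-{2-[(1S,2R,6S)-6-bromo-2-[(E)-2-methoxyethenyl]-1,3-dimethylcyclohex-3-en-1-yl]ethyl}-9-borabicyclo[3.3.1]nonane | C1CC2CCCC(C1)B2CC[C@@]3(C)[C@H](/C=C/OC)C(C)=CC[C@@H]3Br | intermediate
18 | 2-{2-[(1S,2R,6S)-6-bromo-2-[(E)-2-methoxyethenyl]-1,3-dimethylcyclohex-3-en-1-yl]ethyl}cyclopent-2-en-1-one | O=C1CCC=C1CC[C@@]2(C)[C@H](/C=C/OC)C(C)=CC[C@@H]2Br | intermediate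
19 | 2-{2-[(1S,2R,6S)-6-bromo-2-[(E)-2-methoxyethenyl]-1,3-dimethylcyclohex-3-en-1-yl]ethyl}-1-(propan-2-yl)cyclopent-2-en-1-ol (carbinol epimers) | CC(C)C1(O)CCC=C1CC[C@@]2(C)[C@H](/C=C/OC)C(C)=CC[C@@H]2Br | intermediate
20 | 1-{2-[(1S,2R,6S)-6-bromo-2-[(E)-2-methoxyethenyl]-1,3-dimethylcyclohex-3-en-1-yl]ethyl}-2-(propan-2-yl)cyclopenta-1,3-diene (in equilibrium with its 1,5-H-shift tautomers) | CC(C)C1=C(CC[C@@]2(C)[C@H](/C=C/OC)C(C)=CC[C@@H]2Br)CC=C1 | intermediate
21 | tetracyclic diene: target skeleton with C3=C4 and C13=C14 double bonds, 1β-Br, 5α-H, 6β-H, 11-endo-OMe, C15 bridge α on C7 | CO[C@H]1[C@H]2C=C(C(C)C)[C@]3(CC[C@@]4(C)[C@H]([C@H]13)C(C)=CC[C@@H]4Br)C2 | intermediate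
22 | tetracyclic mono-alkene: as 21 with C13–C14 saturated and 14-endo-isopropyl | CO[C@H]1[C@H]2C[C@@H](C(C)C)[C@]3(CC[C@@]4(C)[C@H]([C@H]13)C(C)=CC[C@@H]4Br)C2 | intermediate
23 | 3α,4α-epoxide of 22 | CO[C@H]1[C@H]2C[C@@H](C(C)C)[C@]3(CC[C@@]4(C)[C@H]([C@H]13)[C@@]5(C)O[C@H]5C[C@@H]4Br)C2 | intermediate
24 | CNP0130529.1: 1β-bromo-11-endo-methoxy-4α,10β-dimethyl-14-endo-isopropyl tetracycle, 3α,4β-diol | CO[C@H]1[C@H]2C[C@@H](C(C)C)[C@]3(CC[C@@]4(C)[C@H]([C@H]13)[C@](C)(O)[C@@H](O)C[C@@H]4Br)C2 | target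

**Totals and risks**
Total: 17 steps. Longest linear sequence: 15 steps (steps 2–11 and 13–17, from methacrolein).

Step 15 is the most exposed step. The enol ether is an unactivated dienophile and needs about 180 °C. Dehydration can also give the exocyclic isopropylidene isomer, which cannot cyclise, and the secondary bromide may lose HBr at that temperature. The fallback sets out from 11 and returns at 21, replacing the enol ether by an activated nitroalkene. Hydroboration of 11 (9-BBN, 2.2 equiv) and Suzuki coupling with 16 give hydroxy enone F1. iPrMgCl/CeCl3 gives diol F2. Oxidation with 2,2,6,6-tetramethylpiperidin-1-oxyl and PhI(OAc)2 converts only the primary alcohol into aldehyde F3. Nitroaldol condensation (MeNO2, NH4OAc) gives (E)-nitroalkene F4. Burgess reagent at 25–60 °C then forms nitroalkenyl cyclopentadiene F5, which cyclises under these mild conditions to endo-nitro adduct F6. A Nef reaction (NaOMe, then aqueous TiCl3/NH4OAc) gives ketone F7. Hydride delivery from the exo face (LiBH(s-Bu)3, −78 °C) gives endo alcohol F8. O-Methylation (MeOTf, 2,6-di-tert-butyl-4-methylpyridine) gives 21.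

Step 8 is the second risk. The rearrangement must form a bond next to a quaternary carbon, and n-BuLi can attack the alkyl bromide or promote a [1,2]-shift. The fallback sets out from 9 and returns at 14, using a [3,3] instead of a [2,3] shift. Johnson–Claisen rearrangement (MeC(OEt)3, cat. propionic acid, 140 °C) transfers the same face and gives ethyl ester F9. DIBAL at −78 °C gives aldehyde F10. HC(OMe)3 with pyridinium p-toluenesulfonate gives dimethyl acetal F11. Elimination with TMSOTf/iPr2NEt gives 14 together with (Z)-enol ether F12, which is removed by chromatography. This path is not stereoselective for the enol ether, which is why it is not the main route.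

Step 5 is the third risk. Enone 8 is a β-bromo ketone that loses HBr by E1cB to a cyclohexadienone with any base, and triisopropylsilyl enol ethers are slow in the Saegusa–Ito reaction. The fallback sets out from 5 and returns at 8, and needs neither palladium nor base. Aminosiloxydiene F13 is made from (E)-4-(dimethylamino)-3-methylbut-3-en-2-one with KN(SiMe3)2 and TBSCl. Its hydrogen-bond-catalysed Diels–Alder reaction with 5 (the appropriate enantiomer of trans-2,2-dimethyl-α,α,α′,α′-tetra(1-naphthyl)-1,3-dioxolane-4,5-dimethanol, 20 mol%, toluene, −78 °C; sense of induction to be established on a benchmark reaction) gives cycloadduct F14. Wittig methylenation gives vinyl compound F15. Aqueous HF in MeCN at 0 °C removes the silyl group and eliminates dimethylamine to give 8, which is reduced at once as in step 6.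

**Further compounds**
F1 | step 15 | 2-{2-[(1S,2R,6S)-6-bromo-2-(hydroxymethyl)-1,3-dimethylcyclohex-3-en-1-yl]ethyl}cyclopent-2-en-1-one | O=C1CCC=C1CC[C@@]2(C)[C@H](CO)C(C)=CC[C@@H]2Br
F2 | step 15 | 2-{2-[(1S,2R,6S)-6-bromo-2-(hydroxymethyl)-1,3-dimethylcyclohex-3-en-1-yl]ethyl}-1-(propan-2-yl)cyclopent-2-en-1-ol | CC(C)C1(O)CCC=C1CC[C@@]2(C)[C@H](CO)C(C)=CC[C@@H]2Br
F3 | step 15 | (1R,5S,6S)-5-bromo-6-{2-[5-hydroxy-5-(propan-2-yl)cyclopent-1-en-1-yl]ethyl}-2,6-dimethylcyclohex-2-ene-1-carbaldehyde | CC(C)C1(O)CCC=C1CC[C@@]2(C)[C@H](C=O)C(C)=CC[C@@H]2Br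
F4 | step 15 | 2-{2-[(1S,2R,6S)-6-bromo-1,3-dimethyl-2-[(E)-2-nitroethenyl]cyclohex-3-en-1-yl]ethyl}-1-(propan-2-yl)cyclopent-2-en-1-ol | CC(C)C1(O)CCC=C1CC[C@@]2(C)[C@H](/C=C/[N+](=O)[O-])C(C)=CC[C@@H]2Br
F5 | step 15 | 1-{2-[(1S,2R,6S)-6-bromo-1,3-dimethyl-2-[(E)-2-nitroethenyl]cyclohex-3-en-1-yl]ethyl}-2-(propan-2-yl)cyclopenta-1,3-diene | CC(C)C1=C(CC[C@@]2(C)[C@H](/C=C/[N+](=O)[O-])C(C)=CC[C@@H]2Br)CC=C1
F6 | step 15 | 11-endo-nitro analogue of 21 | [O-][N+](=O)[C@H]1[C@H]2C=C(C(C)C)[C@]3(CC[C@@]4(C)[C@H]([C@H]13)C(C)=CC[C@@H]4Br)C2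
F7 | step 15 | 11-ketone analogue of 21 | O=C1[C@H]2C=C(C(C)C)[C@]3(CC[C@@]4(C)[C@H]([C@H]13)C(C)=CC[C@@H]4Br)C2
F8 | step 15 | 11-endo-alcohol analogue of 21 | O[C@H]1[C@H]2C=C(C(C)C)[C@]3(CC[C@@]4(C)[C@H]([C@H]13)C(C)=CC[C@@H]4Br)C2
F9 | step 8 | ethyl 2-[(1R,5S,6S)-5-bromo-6-ethenyl-2,6-dimethylcyclohex-2-en-1-yl]acetate | C=C[C@@]1(C)[C@H](CC(=O)OCC)C(C)=CC[C@@H]1Br
F10 | step 8 | 2-[(1R,5S,6S)-5-bromo-6-ethenyl-2,6-dimethylcyclohex-2-en-1-yl]acetaldehyde | C=C[C@@]1(C)[C@H](CC=O)C(C)=CC[C@@H]1Br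
F11 | step 8 | (3R,4S,5S)-5-bromo-3-(2,2-dimethoxyethyl)-4-ethenyl-2,4-dimethylcyclohex-1-ene | C=C[C@@]1(C)[C@H](CC(OC)OC)C(C)=CC[C@@H]1Br
F12 | step 8 | (3R,4S,5S)-5-bromo-4-ethenyl-3-[(Z)-2-methoxyethenyl]-2,4-dimethylcyclohex-1-ene | C=C[C@@]1(C)[C@H](/C=C\OC)C(C)=CC[C@@H]1Br
F13 | step 5 | (E)-3-[(tert-butyldimethylsilyl)oxy]-N,N,2-trimethylbuta-1,3-dien-1-amine | CN(C)/C=C(C)/C(=C)O[Si](C)(C)C(C)(C)C
F14 | step 5 | (1R,6S)-6-bromo-4-[(tert-butyldimethylsilyl)oxy]-2-(dimethylamino)-1,3-dimethylcyclohex-3-ene-1-carbaldehyde (C2 epimers) | O=C[C@@]1(C)C(N(C)C)C(C)=C(O[Si](C)(C)C(C)(C)C)C[C@@H]1Br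
F15 | step 5 | (5S,6S)-5-bromo-3-[(tert-butyldimethylsilyl)oxy]-6-ethenyl-N,N,2,6-tetramethylcyclohex-2-en-1-amine (C1 epimers) | C=C[C@@]1(C)C(N(C)C)C(C)=C(O[Si](C)(C)C(C)(C)C)C[C@@H]1Br
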